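## Retrosynthetic overview

- The target is the mono-C-2 epimer of a C2-symmetric bis(2,3-trans-3,4-cis-flavan-4-yl) ether. The last disconnection is therefore one C-2 inversion through a ring-B quinone methide.
- The symmetric ether is cut at C4–O–C4 into two copies of one 3-O-benzyl flavan-4-ol, joined by dehydrative self-etherification with quasi-axial capture.
- The key disconnection is C3–C4 of ring C. The aromatic aldehyde carbon is made nucleophilic as a samarium ketyl (a hydroxy-carbanion equivalent) and joined to the aliphatic aldehyde carbon, which gives the cis-3,4-diol directly.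
- The dialdehyde comes from an (S)-α-aryl-α-aryloxy diester, cut at O1–C2 into a salicylate phenol and an aryl diazoacetate. Asymmetric O–H insertion sets C2.
- Ring order: rings A and B are bought, ring C is closed once in the key step, and the two halves are joined afterwards.

The enantiomer of the ligand in step 3 is chosen to give the S ether.

## Route

Step 1
Reactants: 1 methyl 2,3,4-trihydroxybenzoate
Product: 2 methyl 3,4-bis(benzyloxy)-2-hydroxybenzoate
Conditions: BnBr (2.1 equiv), K2CO3 (2.2 equiv), DMF, 25 °C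
Reagents that add atoms: benzyl bromide, BrCc1ccccc1
Why: Williamson etherification in which the 2-OH is locked in a hydrogen bond to the ester carbonyl and stays free when only two equivalents of halide are offered.

Step 2
Reactants: 3 methyl [4-(benzyloxy)phenyl]acetate
Product: 4 methyl [4-(benzyloxy)phenyl](diazo)acetate
Conditions: 4-acetamidobenzenesulfonyl azide (1.2 equiv), DBU (1.4 equiv), MeCN, 0 °C to rt
Reagents that add atoms: 4-acetamidobenzenesulfonyl azide, CC(=O)Nc1ccc(cc1)S(=O)(=O)N=[N+]=[N-]
Why: Regitz diazo transfer onto the acidic benzylic methylene of an arylacetate, the standard entry to donor/acceptor diazo esters.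

Step 3
Reactants: 2 methyl 3,4-bis(benzyloxy)-2-hydroxybenzoate; 4 methyl [4-(benzyloxy)phenyl](diazo)acetate
Product: 5 methyl 3,4-bis(benzyloxy)-2-{(1S)-1-[4-(benzyloxy)phenyl]-2-methoxy-2-oxoethoxy}benzoate
Conditions: Pd(PhCN)2Cl2 (5 mol %), 7,7'-bis(4-phenyl-4,5-dihydrooxazol-2-yl)-1,1'-spirobiindane (6 mol %; the diastereomer with like axial and central configurations, as the enantiomer that delivers 5), NaB[3,5-(CF3)2C6H3]4 (12 mol %), 5 Å MS, CHCl3, 40 °C, slow addition of 4
Reagents that add atoms: none
Why: Enantioselective metal-carbene O–H insertion of a phenol into an α-aryl-α-diazoacetate, in which the proton shift inside the chiral pocket sets the future C2 as S irreversibly under neutral conditions, and the ester (not an aldehyde) on ring A prevents aldol trapping of the oxonium ylide.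

Step 4
Reactants: 5 methyl 3,4-bis(benzyloxy)-2-{(1S)-1-[4-(benzyloxy)phenyl]-2-methoxy-2-oxoethoxy}benzoate
Product: 6 (2S)-2-[4-(benzyloxy)phenyl]-2-[2,3-bis(benzyloxy)-6-(hydroxymethyl)phenoxy]ethanol
Conditions: LiAlH4 (2.5 equiv), THF, 0 °C, Fieser work-up
Reagents that add atoms: none
Why: Hydride reduction of both esters in one operation, fast enough at 0 °C to outrun enolisation so that the S centre is kept, while benzyl ethers are inert.

Step 5
Reactants: 6 (2S)-2-[4-(benzyloxy)phenyl]-2-[2,3-bis(benzyloxy)-6-(hydroxymethyl)phenoxy]ethanol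
Product: 8 (2S,3R,4R)-7,8-bis(benzyloxy)-2-[4-(benzyloxy)phenyl]chromane-3,4-diol, via dialdehyde 7 (not isolated)
Conditions: Dess–Martin periodinane (2.4 equiv), CH2Cl2, 0 °C, 1 h; filter through Celite, concentrate cold; crude 7 in THF added slowly to SmI2 (3 equiv, 0.1 M), t-BuOH (3 equiv), THF, −78 to −20 °C
Reagents that add atoms: none
Why: Samarium diiodide pinacol cyclisation in which single-electron reduction turns the more easily reduced aromatic aldehyde carbon into a nucleophilic ketyl (α-oxido-benzyl samarium, a hydroxy-carbanion equivalent) that attacks the aliphatic aldehyde carbon, so two electrophilic carbons become the C4–C3 bond and ring C closes; both oxygens chelate one trivalent samarium ion (3,4-cis), while the pseudo-equatorial 2-aryl group and the C3–O bond lying anti to the C2–O1 dipole give 2,3-trans, that is 3R,4R from the S centre, and the base-free oxidation and immediate use protect the labile α-centre of 7.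

Step 6
Reactants: 8 (2S,3R,4R)-7,8-bis(benzyloxy)-2-[4-(benzyloxy)phenyl]chromane-3,4-diol
Product: 9 (2S,3R,4R)-3,7,8-tris(benzyloxy)-2-[4-(benzyloxy)phenyl]chroman-4-ol
Conditions: 2-aminoethyl diphenylborinate (10 mol %), BnBr (1.5 equiv), Ag2O (1.1 equiv), MeCN, 40 °C
Reagents that add atoms: benzyl bromide, BrCc1ccccc1
Why: Borinic-acid-catalysed regioselective alkylation of a cis-1,2-diol, in which the tetracoordinate borinate reacts at its equatorial oxygen (O3) and leaves the quasi-axial benzylic 4-OH free, with no stereocentre touched.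

Step 7
Reactants: 9 (2S,3R,4R)-3,7,8-tris(benzyloxy)-2-[4-(benzyloxy)phenyl]chroman-4-ol (two molecules)
Product: 10 bis{(2S,3R,4R)-3,7,8-tris(benzyloxy)-2-[4-(benzyloxy)phenyl]chroman-4-yl} ether
Conditions: Bi(OTf)3 (2 mol %), 4 Å MS, CH2Cl2 (0.5 M), −20 to 0 °C
Reagents that add atoms: none
Why: Acid-catalysed dehydrative self-etherification of an electron-rich secondary benzylic alcohol (SN1), in which the C4 cation stabilised by O1 and the 7-benzyloxy group is captured by the only free hydroxyl of a second molecule along the quasi-axial trajectory that alcohols are known to follow with 2,3-trans-flavan-4-yl cations, giving 3,4-cis (4R) at the new centre; the non-participating 3-O-benzyl group does not steer attack to the trans face, and reversibility funnels any 4-epimer to the peri-strain-free diaxial ether before the poorly nucleophilic trialkoxy ring A can be C-alkylated.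

Step 8
Reactants: 10 bis{(2S,3R,4R)-3,7,8-tris(benzyloxy)-2-[4-(benzyloxy)phenyl]chroman-4-yl} ether
Product: 11 bis[(2S,3R,4R)-3,7,8-trihydroxy-2-(4-hydroxyphenyl)chroman-4-yl] ether
Conditions: H2 (1 atm), Pd(OH)2/C (20 wt %), THF–MeOH 1:1, rt, stopped once 8 equiv H2 are taken up
Reagents that add atoms: none
Why: Heterogeneous hydrogenolysis in which the eight unhindered PhCH2–O bonds adsorb and cleave much faster than the two hindered, secondary, electron-rich ring C4–O bonds, so under neutral conditions and with early stopping the interflavanyl ether and all six stereocentres survive.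

Step 9
Reactants: 11 bis[(2S,3R,4R)-3,7,8-trihydroxy-2-(4-hydroxyphenyl)chroman-4-yl] ether
Product: 13 (2R,3R,4R)-4-{[(2S,3R,4R)-3,7,8-trihydroxy-2-(4-hydroxyphenyl)chroman-4-yl]oxy}-2-(4-hydroxyphenyl)chromane-3,7,8-triol, via quinone methide 12 (not isolated)
Conditions: degassed aq NaHCO3/Na2CO3 buffer (pH 10), Ar, 40 °C, about 4 h; AcOH to pH 5; Sephadex LH-20 (EtOH), then preparative HPLC; recovered 11 resubmitted
Reagents that add atoms: none
Why: Base-catalysed C-2 epimerisation of a free-phenolic flavan-3-ol, in which the 4'-phenolate expels the ring-A aryloxide O1 to give quinone methide 12 and re-closure on the other face inverts C2 of one half (S to R) without touching C3 or C4; because 11 is C2-symmetric either half gives the same product, the C4 alkoxide is a far poorer leaving group than an aryloxide so the ether link holds, ring A lacks the phloroglucinol carbon nucleophilicity that diverts catechins, and the equilibrium mixture (about one third 13 per pass) is separated from 11 and the doubly epimerised ether, both of which re-enter the same equilibrium.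

## Compound list

1 | methyl 2,3,4-trihydroxybenzoate | COC(=O)c1ccc(O)c(O)c1O | starting material
2 | methyl 3,4-bis(benzyloxy)-2-hydroxybenzoate | COC(=O)c1ccc(OCc2ccccc2)c(OCc2ccccc2)c1O | intermediate
3 | methyl [4-(benzyloxy)phenyl]acetate | COC(=O)Cc1ccc(OCc2ccccc2)cc1 | starting material
4 | methyl [4-(benzyloxy)phenyl](diazo)acetate | COC(=O)C(=[N+]=[N-])c1ccc(OCc2ccccc2)cc1 | intermediate
5 | methyl 3,4-bis(benzyloxy)-2-{(1S)-1-[4-(benzyloxy)phenyl]-2-methoxy-2-oxoethoxy}benzoate | COC(=O)c1ccc(OCc2ccccc2)c(OCc2ccccc2)c1O[C@@H](c1ccc(OCc2ccccc2)cc1)C(=O)OC | intermediate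
6 | (2S)-2-[4-(benzyloxy)phenyl]-2-[2,3-bis(benzyloxy)-6-(hydroxymethyl)phenoxy]ethanol | OCc1ccc(OCc2ccccc2)c(OCc2ccccc2)c1O[C@@H](c1ccc(OCc2ccccc2)cc1)CO | intermediate
7 | 3,4-bis(benzyloxy)-2-{(1S)-1-[4-(benzyloxy)phenyl]-2-oxoethoxy}benzaldehyde (dialdehyde, used crude) | O=Cc1ccc(OCc2ccccc2)c(OCc2ccccc2)c1O[C@@H](c1ccc(OCc2ccccc2)cc1)C=O | intermediate
8 | (2S,3R,4R)-7,8-bis(benzyloxy)-2-[4-(benzyloxy)phenyl]chromane-3,4-diol (2,3-trans-3,4-cis) | O[C@@H]1c2ccc(OCc3ccccc3)c(OCc3ccccc3)c2O[C@@H](c2ccc(OCc3ccccc3)cc2)[C@@H]1O | intermediate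
9 | (2S,3R,4R)-3,7,8-tris(benzyloxy)-2-[4-(benzyloxy)phenyl]chroman-4-ol | O[C@@H]1c2ccc(OCc3ccccc3)c(OCc3ccccc3)c2O[C@@H](c2ccc(OCc3ccccc3)cc2)[C@@H]1OCc1ccccc1 | intermediate
10 | bis{(2S,3R,4R)-3,7,8-tris(benzyloxy)-2-[4-(benzyloxy)phenyl]chroman-4-yl} ether (C2-symmetric) | O([C@@H]1c2ccc(OCc3ccccc3)c(OCc3ccccc3)c2O[C@@H](c2ccc(OCc3ccccc3)cc2)[C@@H]1OCc1ccccc1)[C@@H]1c2ccc(OCc3ccccc3)c(OCc3ccccc3)c2O[C@@H](c2ccc(OCc3ccccc3)cc2)[C@@H]1OCc1ccccc1 | intermediate
11 | bis[(2S,3R,4R)-3,7,8-trihydroxy-2-(4-hydroxyphenyl)chroman-4-yl] ether (C2-symmetric) | O([C@@H]1c2ccc(O)c(O)c2O[C@@H](c2ccc(O)cc2)[C@@H]1O)[C@@H]1c2ccc(O)c(O)c2O[C@@H](c2ccc(O)cc2)[C@@H]1O | intermediate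
12 | ring-B para-quinone methide of 11: one half opened at O1–C2 to the 4-alkylidenecyclohexa-2,5-dienone with a 2,3,4-trihydroxyphenyl ring A, C3 and C4 unchanged, other half intact | O=C1C=CC(=C[C@H](O)[C@H](O[C@@H]2c3ccc(O)c(O)c3O[C@@H](c3ccc(O)cc3)[C@@H]2O)c2ccc(O)c(O)c2O)C=C1 | intermediate
13 | (2R,3R,4R)-4-{[(2S,3R,4R)-3,7,8-trihydroxy-2-(4-hydroxyphenyl)chroman-4-yl]oxy}-2-(4-hydroxyphenyl)chromane-3,7,8-triol (CNP0241481.1) | Oc1ccc([C@H]2Oc3c(ccc(O)c3O)[C@@H](O[C@@H]3c4ccc(O)c(O)c4O[C@@H](c4ccc(O)cc4)[C@@H]3O)[C@H]2O)cc1 | target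

## Step count

Total step count: 9.

Longest linear sequence: 8 (steps 1 and 3 to 9, or steps 2 to 9). Both halves of the dimer come from the same monomer.

## Steps most likely to fail

**Step 5.** Dialdehyde 7 may enolise, racemise or close by aldol before the ketyl forms, and the diol ratio may be poor.
- The fallback sets out from 7.
- Low-valent titanium (TiCl4, Zn, pyridine, THF, reflux) carries the same reductive carbonyl–carbonyl coupling through to the alkene (2R)-7,8-bis(benzyloxy)-2-[4-(benzyloxy)phenyl]-2H-chromene F1. The spatial arrangement at C2 is unchanged; only the descriptor changes.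
- OsO4 (cat.)/NMO dihydroxylation on the face opposite to the 2-aryl group then sets C3 and C4 together.
- This comes back to the route at 8.

**Step 7.** Elimination to the 3-benzyloxyflav-3-ene, C-alkylation of ring A, or a mixture of C4 epimers may win under equilibrating acid.
- The fallback sets out from 9 and separates the roles of donor and acceptor.
- Half of 9 is converted with PhSH and catalytic Bi(OTf)3 (CH2Cl2, −20 °C) into (2S,3S,4R)-3,7,8-tris(benzyloxy)-2-[4-(benzyloxy)phenyl]-4-(phenylsulfanyl)chromane F2.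
- F2 is then activated with AgBF4 in the presence of 2,6-di-tert-butyl-4-methylpyridine, 4 Å MS and the other half of 9 (CH2Cl2–THF, −40 °C).
- Capture is then kinetic and acid-free, and the acceptor keeps its 4R centre.
- This comes back to the route at 10.

**Step 9.** The equilibrium may be unfavourable, the catechol rings may oxidise, or the dimer may be lost at pH 10.
- The fallback sets out from 8 and moves the epimerisation to the monomer.
- Hydrogenolysis (H2, Pd(OH)2/C, THF–MeOH) gives (2S,3R,4R)-2-(4-hydroxyphenyl)chromane-3,4,7,8-tetrol F3.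
- Part of F3 is equilibrated at pH 10 under argon to its separable C-2 epimer (2R,3R,4R)-2-(4-hydroxyphenyl)chromane-3,4,7,8-tetrol F4.
- F3 is then added slowly to an excess of F4 in dilute aqueous acid (pH 3, rt). The quasi-axial 4-OH of F3 ionises much faster than the quasi-equatorial 4-OH of F4.
- The cation is taken up quasi-axially by the 4-OH of F4. The 4-O-3 regioisomer is removed by chromatography.
- This comes back to the route at 13.

## Further compounds

F1 | step 5 | (2R)-7,8-bis(benzyloxy)-2-[4-(benzyloxy)phenyl]-2H-chromene | O1c2c(OCc3ccccc3)c(OCc3ccccc3)ccc2C=C[C@@H]1c1ccc(OCc2ccccc2)cc1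
F2 | step 7 | (2S,3S,4R)-3,7,8-tris(benzyloxy)-2-[4-(benzyloxy)phenyl]-4-(phenylsulfanyl)chromane | c1ccccc1S[C@@H]1c2ccc(OCc3ccccc3)c(OCc3ccccc3)c2O[C@@H](c2ccc(OCc3ccccc3)cc2)[C@@H]1OCc1ccccc1
F3 | step 9 | (2S,3R,4R)-2-(4-hydroxyphenyl)chromane-3,4,7,8-tetrol | O[C@@H]1c2ccc(O)c(O)c2O[C@@H](c2ccc(O)cc2)[C@@H]1O
F4 | step 9 | (2R,3R,4R)-2-(4-hydroxyphenyl)chromane-3,4,7,8-tetrol | O[C@@H]1c2ccc(O)c(O)c2O[C@H](c2ccc(O)cc2)[C@@H]1O
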